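**Strategy.** The synthesis rests on one disconnection: ring A and the 13-membered para-cyclophane are closed together by a macrocyclising intramolecular Diels–Alder reaction. The precursor is a trans-fused ring B/ring C bicycle whose cyclopentene carries a 2-acetoxyvinyl group (a 1-acetoxy-diene) and, through its aryl ether strap, the lactam bearing a cis-penta-2,4-dienoyl group. The cycloaddition joins the acetoxy-bearing diene terminus to the vinyl-bearing carbon and the ring-B terminus to the acyl-bearing carbon, exploiting the cis vinyl/acyl pair on ring A and the syn ether oxygen on ring B. The allylic acetate then serves a diazene transposition that places the ring A alkene and the trans A/B fusion.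

Key step: step 24

Remark: ring A is the cyclohexene, ring B the cyclopentane and ring C the dimethylcyclohexane; "C-k" is the ring B carbon that carries the aryloxy group.
Remark: the hemiaminal carbon of the lactam is assumed to equilibrate by ring–chain tautomerism to the epimer with hydroxyl cis to the neighbouring oxygen, as in the target.

**Fragment A (ring B/ring C enol triflate)**

Step 1
Reactants: 1 cis-3,5-dimethylcyclohexanone
Product: 2 (3S,5R)-3,5-dimethyl-1-(trimethylsilyloxy)cyclohex-1-ene
Conditions: lithium (S,S)-bis(1-phenylethyl)amide, Me3SiCl (internal quench), THF, −100 → −78 °C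
Reagents that add atoms: chlorotrimethylsilane C[Si](C)(C)Cl
Why: Desymmetrising deprotonation of the meso ketone by the chiral lithium amide should remove one enantiotopic α-proton and so fix the absolute configuration of both methyl-bearing carbons of ring C.

Step 2
Reactants: 2 (3S,5R)-3,5-dimethyl-1-(trimethylsilyloxy)cyclohex-1-ene
Product: 3 all-equatorial 2-(dimethoxymethyl)-3,5-dimethylcyclohexan-1-one
Conditions: HC(OMe)3, Me3SiOTf (cat.), CH2Cl2, −78 °C
Reagents that add atoms: trimethyl orthoformate COC(OC)OC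
Why: Mukaiyama-type addition of the enol silane to the dialkoxycarbenium ion installs the masked formyl carbon, which should settle trans to the adjacent methyl group because this centre stays epimerisable next to the ketone.

Step 3
Reactants: 3 all-equatorial 2-(dimethoxymethyl)-3,5-dimethylcyclohexan-1-one
Product: 4 2-(dimethoxymethyl)-3,5-dimethylcyclohexane-1-carbonitrile
Conditions: TosMIC, KOtBu, EtOH, DME, 0 → 40 °C
Reagents that add atoms: tosylmethyl isocyanide Cc1ccc(cc1)S(=O)(=O)C[N+]#[C-]
Why: Van Leusen reductive cyanation homologates the ketone to the nitrile without touching the acetal; the configuration at the new centre is corrected in step 4.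

Step 4
Reactants: 4 2-(dimethoxymethyl)-3,5-dimethylcyclohexane-1-carbonitrile
Product: 6 all-equatorial 1-[2-(dimethoxymethyl)-3,5-dimethylcyclohexyl]ethan-1-one, via methyl ketimine 5 (not isolated)
Conditions: MeLi, Et2O, −20 → 0 °C; H2O, SiO2; then NaOMe (cat.), MeOH, 23 °C
Reagents that add atoms: methyllithium [Li]C; water O
Why: Organolithium addition to the nitrile and imine hydrolysis give the methyl ketone, and methoxide equilibration should place the acetyl group equatorial, trans to the fixed acetal-bearing carbon.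

Step 5
Reactants: 6 all-equatorial 1-[2-(dimethoxymethyl)-3,5-dimethylcyclohexyl]ethan-1-one
Product: 7 all-equatorial 2-acetyl-4,6-dimethylcyclohexane-1-carbaldehyde
Conditions: CF3CO2H, H2O, CHCl3, 0 °C
Reagents that add atoms: water O
Why: Acid hydrolysis of the dimethyl acetal releases the aldehyde while both carbonyl-bearing centres keep their diequatorial (trans) arrangement.

Step 6
Reactants: 7 all-equatorial 2-acetyl-4,6-dimethylcyclohexane-1-carbaldehyde
Product: 8 trans-fused 3-hydroxy-4,6-dimethyloctahydro-1H-inden-1-one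
Conditions: proline (30 mol %, the antipode that furnishes 8), DMSO, 23 °C
Reagents that add atoms: none
Why: Amine-catalysed 5-enolexo intramolecular aldol addition of the methyl ketone enamine to the aldehyde closes ring B under mild conditions that should keep the trans fusion and place the hydroxyl pseudo-equatorial, cis to the adjacent ring-fusion hydrogen.

Step 7
Reactants: 8 trans-fused 3-hydroxy-4,6-dimethyloctahydro-1H-inden-1-one
Product: 9 tert-butyldimethylsilyl ether of 8
Conditions: t-BuMe2SiOTf, 2,6-lutidine, CH2Cl2, −78 °C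
Reagents that add atoms: tert-butyldimethylsilyl triflate CC(C)(C)[Si](C)(C)OS(=O)(=O)C(F)(F)F
Why: Silylation of the secondary alcohol under non-basic conditions avoids retro-aldol cleavage and β-elimination.

Step 8
Reactants: 9 tert-butyldimethylsilyl ether of 8
Product: 10 1-(tert-butyldimethylsilyloxy)-5,7-dimethyl-3a,4,5,6,7,7a-hexahydro-1H-inden-3-yl trifluoromethanesulfonate
Conditions: KN(SiMe3)2, THF, −78 °C; PhNTf2
Reagents that add atoms: N-phenylbis(trifluoromethanesulfonimide) O=S(=O)(N(c1ccccc1)S(=O)(=O)C(F)(F)F)C(F)(F)F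
Why: Kinetic deprotonation at the methylene rather than the ring-fusion methine, followed by enolate O-sulfonylation, gives the less substituted enol triflate and leaves the fusion untouched.

Step 9
Reactants: 10 1-(tert-butyldimethylsilyloxy)-5,7-dimethyl-3a,4,5,6,7,7a-hexahydro-1H-inden-3-yl trifluoromethanesulfonate
Product: 11 1-hydroxy-5,7-dimethyl-3a,4,5,6,7,7a-hexahydro-1H-inden-3-yl trifluoromethanesulfonate (fragment A)
Conditions: HF·pyridine, THF, 0 → 23 °C
Reagents that add atoms: none
Why: Fluoride-mediated desilylation frees the allylic alcohol; the vinyl triflate is stable to these conditions.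

**Fragment W (phenol, masked acyl lactam, cis-diene)**

Step 10
Reactants: 12 (4-bromophenoxy)triisopropylsilane; 13 (R)-epichlorohydrin
Product: 16 (R)-2-[4-(triisopropylsilyloxy)benzyl]oxirane, via aryl Grignard reagent 14 (not isolated), via chlorohydrin 15 (not isolated)
Conditions: Mg, THF; CuI (10 mol %), 13, −40 → 0 °C; then NaOH (aq), 23 °C
Reagents that add atoms: none
Why: Copper-catalysed Grignard opening of the epoxide terminus and base-induced SN2 closure of the chlorohydrin carry the stereocentre of 13 over unchanged.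

Step 11
Reactants: 16 (R)-2-[4-(triisopropylsilyloxy)benzyl]oxirane; 17 (phenylthio)acetic acid
Product: 19 (5R)-3-(phenylthio)-5-[4-(triisopropylsilyloxy)benzyl]dihydrofuran-2(3H)-one, via hydroxy acid 18 (not isolated)
Conditions: 17, LiN(i-Pr)2 (2.1 equiv), THF, −78 → 0 °C; 16; AcOH; then TsOH (cat.), PhH, 80 °C
Reagents that add atoms: none
Why: The carboxylate dianion opens the epoxide at its terminal carbon (SN2) and the γ-hydroxy acid lactonises; the sulfur-bearing centre is removed in step 12.

Step 12
Reactants: 19 (5R)-3-(phenylthio)-5-[4-(triisopropylsilyloxy)benzyl]dihydrofuran-2(3H)-one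
Product: 21 (R)-5-[4-(triisopropylsilyloxy)benzyl]furan-2(5H)-one, via sulfoxide 20 (not isolated)
Conditions: mCPBA, CH2Cl2, −78 °C; then PhMe, 110 °C
Reagents that add atoms: none
Why: Sulfide oxidation and thermal syn-elimination of the sulfoxide introduce the conjugated double bond of the butenolide.

Step 13
Reactants: 22 3-(trimethylsilyl)prop-2-ynal
Product: 23 3-(trimethylsilyl)prop-2-ynal oxime
Conditions: NH2OH·HCl, NaOAc, EtOH/H2O, 23 °C
Reagents that add atoms: hydroxylamine hydrochloride Cl.NO
Why: Simple oxime condensation gives the nitrile oxide precursor.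

Step 14
Reactants: 21 (R)-5-[4-(triisopropylsilyloxy)benzyl]furan-2(5H)-one; 23 3-(trimethylsilyl)prop-2-ynal oxime
Product: 25 cis-fused isoxazoline lactone, via nitrile oxide 24 (not isolated)
Conditions: NaOCl (aq), CH2Cl2, 0 → 23 °C
Reagents that add atoms: none
Why: Hypochlorite oxidation gives the nitrile oxide, whose 1,3-dipolar cycloaddition to the butenolide should occur on the face opposite the arylmethyl group with oxygen bonding to the β-carbon; this sets the future C-4 carbinol of the lactam and joins C-3 to the future acyl carbon.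

Step 15
Reactants: 25 cis-fused isoxazoline lactone
Product: 26 isoxazoline hydroxy amide
Conditions: NH3, MeOH, 0 → 23 °C
Reagents that add atoms: ammonia N
Why: Aminolysis of the γ-lactone gives the primary amide and frees the secondary alcohol.

Step 16
Reactants: 26 isoxazoline hydroxy amide
Product: 28 cis-fused isoxazoline hydroxy lactam, via keto amide 27 (not isolated)
Conditions: Dess–Martin periodinane, CH2Cl2, 23 °C
Reagents that add atoms: none
Why: Alcohol oxidation gives a γ-keto amide whose nitrogen adds to the ketone; the hemiaminal should settle with the arylmethyl group on the convex face, hydroxyl cis to the ring oxygen.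

Step 17
Reactants: 28 cis-fused isoxazoline hydroxy lactam
Product: 29 ethynyl isoxazoline lactam phenol
Conditions: Bu4NF, AcOH, THF, 0 °C
Reagents that add atoms: none
Why: Buffered fluoride removes the aryl silyl ether and the alkynyl silane without opening the base-sensitive isoxazoline.

Step 18
Reactants: 29 ethynyl isoxazoline lactam phenol
Product: 30 enynyl isoxazoline lactam phenol
Conditions: vinyl bromide, Pd(PPh3)4 (5 mol %), CuI (10 mol %), Et3N, THF, 23 °C
Reagents that add atoms: vinyl bromide C=CBr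
Why: Sonogashira coupling of the terminal alkyne with vinyl bromide gives the conjugated enyne.

Step 19
Reactants: 30 enynyl isoxazoline lactam phenol
Product: 31 cis-dienyl isoxazoline lactam phenol (fragment W)
Conditions: Zn (activated with Cu(OAc)2 and AgNO3), MeOH/H2O, 23 °C
Reagents that add atoms: none
Why: Zinc-mediated cis-semireduction of the conjugated alkyne (Boland reduction) should give the cis-diene without reducing the terminal vinyl group or the N–O bond.

**Union and endgame**

Step 20
Reactants: 11 1-hydroxy-5,7-dimethyl-3a,4,5,6,7,7a-hexahydro-1H-inden-3-yl trifluoromethanesulfonate (fragment A); 31 cis-dienyl isoxazoline lactam phenol (fragment W)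
Product: 32 aryl ether enol triflate
Conditions: PPh3, DIAD, PhMe, 0 → 23 °C
Reagents that add atoms: none
Why: Mitsunobu etherification by the phenol proceeds with SN2 inversion at C-k, placing the aryloxy group on the face required in the target; the electron-poor vinyl triflate disfavours ionisation.

Step 21
Reactants: 32 aryl ether enol triflate
Product: 33 (E)-dienyl pinacol boronate
Conditions: (E)-1,2-bis(pinacolboryl)ethene (3 equiv), Pd(PPh3)4 (5 mol %), K3PO4 (aq), THF, 45 °C
Reagents that add atoms: (E)-1,2-bis(4,4,5,5-tetramethyl-1,3,2-dioxaborolan-2-yl)ethene CC1(C)OB(OC1(C)C)/C=C/B2OC(C)(C)C(C)(C)O2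
Why: Suzuki–Miyaura mono-coupling of the enol triflate with the excess diboryl ethene builds the diene with retention of the E geometry.

Step 22
Reactants: 33 (E)-dienyl pinacol boronate
Product: 34 (E)-dienyl acetate
Conditions: Cu(OAc)2 (2.2 equiv), Et3N, MeCN, air, 23 °C
Reagents that add atoms: copper diacetate CC(=O)[O-].CC(=O)[O-].[Cu+2]
Why: Copper-mediated oxidative C–O coupling of the alkenyl boronate with acetate (Chan–Lam type) gives the enol acetate with retention of alkene geometry.

Step 23
Reactants: 34 (E)-dienyl acetate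
Product: 36 cis-dienoyl dihydroxy lactam (cycloaddition precursor), via β-hydroxy imine 35 (not isolated)
Conditions: SmI2, THF, 0 °C; then B(OH)3, MeOH/H2O, 23 °C
Reagents that add atoms: water O
Why: Reductive N–O cleavage and imine hydrolysis unmask the isoxazoline as the β-hydroxy ketone, so the acidic, activated cis-dienone appears only directly before the key step.

Step 24
Reactants: 36 cis-dienoyl dihydroxy lactam
Product: 37 macrocyclic cycloadduct with allylic acetate
Conditions: PhMe (1 mM), BHT (cat.), 90 °C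
Reagents that add atoms: none
Why: A thermal suprafacial [4+2] cycloaddition joins the 1-acetoxy-diene of rings B/C with the cis-enone of the enolised 3-acyl lactam; the closest known reaction type is a type-1 intramolecular Diels–Alder macrocyclisation. Ring A closes as the six-membered cycloadduct, and the 13-membered para-cyclophane closes as the fused ring when the ring-B diene terminus bonds to the acyl-bearing dienophile carbon. The A/B fusion methine is set by delivery of the dienophile from the face of the C-k aryloxy group, where the strap originates; the vinyl- and acyl-bearing carbons are set cis by the Z dienophile, and the acetoxy carbon by the E diene. The step needs the exo orientation, which is expected because the endo mode would push the lactam and vinyl group over the three axial hydrogens on that face of ring C. Regiochemistry is fixed by the strap, and high dilution with a radical inhibitor should suppress oligomerisation and cis-to-trans isomerisation of the dienone.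

Step 25
Reactants: 37 macrocyclic cycloadduct with allylic acetate
Product: 40 target, via N-allyl sulfonyl hydrazone 38 (not isolated), via allylic diazene 39 (not isolated)
Conditions: N-isopropylidene-N'-(2-nitrobenzenesulfonyl)hydrazine, i-Pr2NEt, [Pd(allyl)Cl]2 (5 mol %), PPh3 (20 mol %), THF, 23 °C; then CF3CH2OH/H2O (1:1), AcOH, 23 °C
Reagents that add atoms: none
Why: Palladium-catalysed allylic substitution by the hydrazone nitrogen should occur with net retention at the less hindered terminus, and the derived diazene loses dinitrogen by a retro-ene shift that delivers hydrogen suprafacially to the ring-fusion carbon, moving the alkene into place and setting the trans A/B fusion.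

**Compound list**

1 | cis-3,5-dimethylcyclohexanone (meso) | O=C1C[C@H](C)C[C@H](C)C1 | starting material
2 | (3S,5R)-3,5-dimethyl-1-(trimethylsilyloxy)cyclohex-1-ene | C[Si](C)(C)OC1=C[C@@H](C)C[C@@H](C)C1 | intermediate
3 | 2-(dimethoxymethyl)-3,5-dimethylcyclohexan-1-one, all substituents equatorial (acetal trans to neighbouring methyl, methyls cis) | O=C1C[C@H](C)C[C@H](C)[C@H]1C(OC)OC | intermediate
4 | 2-(dimethoxymethyl)-3,5-dimethylcyclohexane-1-carbonitrile, drawn as the all-equatorial epimer | N#C[C@@H]1C[C@H](C)C[C@H](C)[C@H]1C(OC)OC | intermediate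
5 | N-unsubstituted methyl ketimine from 4 | CC(=N)[C@@H]1C[C@H](C)C[C@H](C)[C@H]1C(OC)OC | intermediate
6 | 1-[2-(dimethoxymethyl)-3,5-dimethylcyclohexyl]ethan-1-one, all-equatorial | CC(=O)[C@@H]1C[C@H](C)C[C@H](C)[C@H]1C(OC)OC | intermediate
7 | 2-acetyl-4,6-dimethylcyclohexane-1-carbaldehyde, all-equatorial | CC(=O)[C@@H]1C[C@H](C)C[C@H](C)[C@H]1C=O | intermediate
8 | trans-fused 3-hydroxy-4,6-dimethyloctahydro-1H-inden-1-one, hydroxyl cis to the adjacent ring-fusion hydrogen | O=C1[C@@H]2C[C@H](C)C[C@H](C)[C@H]2[C@H](O)C1 | intermediate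
9 | tert-butyldimethylsilyl ether of 8 | O=C1[C@@H]2C[C@H](C)C[C@H](C)[C@H]2[C@H](O[Si](C)(C)C(C)(C)C)C1 | intermediate
10 | trans-fused 1-(tert-butyldimethylsilyloxy)-5,7-dimethyl-3a,4,5,6,7,7a-hexahydro-1H-inden-3-yl triflate | FC(F)(F)S(=O)(=O)OC1=C[C@@H](O[Si](C)(C)C(C)(C)C)[C@@H]2[C@@H](C)C[C@@H](C)C[C@@H]12 | intermediate
11 | trans-fused 1-hydroxy-5,7-dimethyl-3a,4,5,6,7,7a-hexahydro-1H-inden-3-yl triflate (fragment A) | FC(F)(F)S(=O)(=O)OC1=C[C@@H](O)[C@@H]2[C@@H](C)C[C@@H](C)C[C@@H]12 | intermediate
12 | (4-bromophenoxy)triisopropylsilane | CC(C)[Si](C(C)C)(C(C)C)Oc1ccc(Br)cc1 | starting material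
13 | (R)-epichlorohydrin | ClC[C@H]1CO1 | starting material
14 | [4-(triisopropylsilyloxy)phenyl]magnesium bromide | CC(C)[Si](C(C)C)(C(C)C)Oc1ccc([Mg]Br)cc1 | intermediate
15 | (R)-1-chloro-3-[4-(triisopropylsilyloxy)phenyl]propan-2-ol | CC(C)[Si](C(C)C)(C(C)C)Oc1ccc(cc1)C[C@@H](O)CCl | intermediate
16 | (R)-2-[4-(triisopropylsilyloxy)benzyl]oxirane | CC(C)[Si](C(C)C)(C(C)C)Oc1ccc(cc1)C[C@@H]2CO2 | intermediate
17 | (phenylthio)acetic acid | OC(=O)CSc1ccccc1 | starting material
18 | (4R)-4-hydroxy-2-(phenylthio)-5-[4-(triisopropylsilyloxy)phenyl]pentanoic acid (mixture at C-2) | CC(C)[Si](C(C)C)(C(C)C)Oc1ccc(cc1)C[C@@H](O)CC(Sc2ccccc2)C(O)=O | intermediate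
19 | (5R)-3-(phenylthio)-5-[4-(triisopropylsilyloxy)benzyl]dihydrofuran-2(3H)-one (mixture at C-3) | CC(C)[Si](C(C)C)(C(C)C)Oc1ccc(cc1)C[C@@H]2CC(Sc3ccccc3)C(=O)O2 | intermediate
20 | sulfoxide of 19 | CC(C)[Si](C(C)C)(C(C)C)Oc1ccc(cc1)C[C@@H]2CC(S(=O)c3ccccc3)C(=O)O2 | intermediate
21 | (R)-5-[4-(triisopropylsilyloxy)benzyl]furan-2(5H)-one | CC(C)[Si](C(C)C)(C(C)C)Oc1ccc(cc1)C[C@H]2OC(=O)C=C2 | intermediate
22 | 3-(trimethylsilyl)prop-2-ynal | C[Si](C)(C)C#CC=O | starting material
23 | 3-(trimethylsilyl)prop-2-ynal oxime | C[Si](C)(C)C#CC=NO | intermediate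
24 | 3-(trimethylsilyl)prop-2-ynenitrile oxide | C[Si](C)(C)C#CC#[N+][O-] | intermediate
25 | cis-fused 3a,6a-dihydrofuro[3,4-d]isoxazol-4(6H)-one with 3-(trimethylsilylethynyl) and, on the face opposite the isoxazoline, 6-[4-(triisopropylsilyloxy)benzyl] | CC(C)[Si](C(C)C)(C(C)C)Oc1ccc(cc1)C[C@H]2OC(=O)[C@H]3[C@@H]2ON=C3C#C[Si](C)(C)C | intermediate
26 | 4,5-dihydroisoxazole-4-carboxamide with 3-(trimethylsilylethynyl) and 5-[1-hydroxy-2-arylethyl], 4,5-cis | CC(C)[Si](C(C)C)(C(C)C)Oc1ccc(cc1)C[C@@H](O)[C@H]2ON=C(C#C[Si](C)(C)C)[C@H]2C(N)=O | intermediate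
27 | keto amide from 26 (carbinol oxidised) | CC(C)[Si](C(C)C)(C(C)C)Oc1ccc(cc1)CC(=O)[C@H]2ON=C(C#C[Si](C)(C)C)[C@H]2C(N)=O | intermediate
28 | cis-fused 6-hydroxy-6-[4-(triisopropylsilyloxy)benzyl]-3-(trimethylsilylethynyl)-3a,5,6,6a-tetrahydro-4H-pyrrolo[3,4-d]isoxazol-4-one, hydroxyl cis to ring oxygen | CC(C)[Si](C(C)C)(C(C)C)Oc1ccc(cc1)C[C@@]2(O)NC(=O)[C@H]3[C@@H]2ON=C3C#C[Si](C)(C)C | intermediate
29 | 3-ethynyl-6-hydroxy-6-(4-hydroxybenzyl) analogue of 28 | Oc1ccc(cc1)C[C@@]2(O)NC(=O)[C@H]3[C@@H]2ON=C3C#C | intermediate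
30 | 3-(but-3-en-1-ynyl) analogue of 29 | Oc1ccc(cc1)C[C@@]2(O)NC(=O)[C@H]3[C@@H]2ON=C3C#CC=C | intermediate
31 | 3-[(Z)-buta-1,3-dienyl] analogue of 29 (fragment W) | Oc1ccc(cc1)C[C@@]2(O)NC(=O)[C@H]3[C@@H]2ON=C3/C=C\C=C | intermediate
32 | aryl ether of fragments A and W: enol triflate, aryloxy on C-k inverted relative to 11 | FC(F)(F)S(=O)(=O)OC1=C[C@H](Oc3ccc(cc3)C[C@@]4(O)NC(=O)[C@H]5[C@@H]4ON=C5/C=C\C=C)[C@@H]2[C@@H](C)C[C@@H](C)C[C@@H]12 | intermediate
33 | (E)-2-(pinacolboryl)vinyl analogue of 32 | CC6(C)OB(OC6(C)C)/C=C/C1=C[C@H](Oc3ccc(cc3)C[C@@]4(O)NC(=O)[C@H]5[C@@H]4ON=C5/C=C\C=C)[C@@H]2[C@@H](C)C[C@@H](C)C[C@@H]12 | intermediate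
34 | (E)-2-acetoxyvinyl analogue of 32 | CC(=O)O/C=C/C1=C[C@H](Oc3ccc(cc3)C[C@@]4(O)NC(=O)[C@H]5[C@@H]4ON=C5/C=C\C=C)[C@@H]2[C@@H](C)C[C@@H](C)C[C@@H]12 | intermediate
35 | β-hydroxy N-H ketimine from N–O cleavage of 34 | CC(=O)O/C=C/C1=C[C@H](Oc3ccc(cc3)C[C@@]4(O)NC(=O)[C@H](C(=N)/C=C\C=C)[C@@H]4O)[C@@H]2[C@@H](C)C[C@@H](C)C[C@@H]12 | intermediate
36 | 3-[(Z)-penta-2,4-dienoyl]-4,5-dihydroxy lactam (enol form) tethered to the (E)-acetoxy-diene | CC(=O)O/C=C/C1=C[C@H](Oc3ccc(cc3)C[C@@]4(O)NC(=O)/C(=C(\O)/C=C\C=C)[C@@H]4O)[C@@H]2[C@@H](C)C[C@@H](C)C[C@@H]12 | intermediate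
37 | macrocyclic cycloadduct: ring A with allylic acetate trans to the vinyl group and alkene at the future A/B fusion carbon | C=C[C@@H]1[C@@H](OC(C)=O)C=C2[C@@H]3C[C@H](C)C[C@H](C)[C@H]3[C@H]3Oc4ccc(cc4)C[C@@]4(O)NC(=O)/C(=C(\O)[C@H]1[C@@H]23)[C@@H]4O | intermediate
38 | N-allyl N-(2-nitrobenzenesulfonyl) acetone hydrazone from 37 | C=C[C@@H]1[C@@H](N(N=C(C)C)S(=O)(=O)c5ccccc5[N+](=O)[O-])C=C2[C@@H]3C[C@H](C)C[C@H](C)[C@H]3[C@H]3Oc4ccc(cc4)C[C@@]4(O)NC(=O)/C(=C(\O)[C@H]1[C@@H]23)[C@@H]4O | intermediate
39 | allylic monoalkyl diazene | C=C[C@@H]1[C@@H](N=N)C=C2[C@@H]3C[C@H](C)C[C@H](C)[C@H]3[C@H]3Oc4ccc(cc4)C[C@@]4(O)NC(=O)/C(=C(\O)[C@H]1[C@@H]23)[C@@H]4O | intermediate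
40 | target | C=C[C@@H]1C=C[C@@H]2[C@@H]3C[C@H](C)C[C@H](C)[C@H]3[C@H]3Oc4ccc(cc4)C[C@@]4(O)NC(=O)/C(=C(\O)[C@H]1[C@@H]23)[C@@H]4O | target

**Totals.** Total step count: 25. Longest linear sequence: 15 steps (steps 10–12 and 14–25; steps 1–9 followed by 20–25 is equally long).

**Steps most likely to fail**

Step 24. The cycloaddition may pass through the endo orientation, or the cis-dienone may isomerise to the trans-dienone before it cyclises. The fallback uses that behaviour instead of fighting it and sets out from 36. Catalytic I2 in CH2Cl2 isomerises 36 to the all-trans dienone, the (E)-penta-2,4-dienoyl lactam F1. Heating F1 under the conditions of step 24 in the acyl-endo mode should place the vinyl group exo, giving the cycloadduct epimeric at the acyl-bearing carbon F2. Equilibration of F2 with DBU in THF should move the acyl group into the equatorial position, and the route is rejoined at 37.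

Step 25. The allylpalladium intermediate may be captured by the enolised tricarbonyl, or may lose a β-hydrogen, instead of reacting with the hydrazone. The fallback re-masks the acidic groups before the palladium step and sets out from 37. Me3SiCl and imidazole in DMF give the tris(trimethylsilyl) ether F3. The same allylic substitution then gives the silylated N-allyl sulfonyl hydrazone F4. Aqueous trifluoroethanol with AcOH removes the silyl groups and the isopropylidene group, and diazene 39 collapses to 40, where the route is rejoined.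

Step 6. The reversible aldol may drift to the cis-fused hydrindanone, dehydrate, or give the wrong carbinol epimer. The fallback closes ring B irreversibly at low temperature and sets out from 6. LiN(i-Pr)2 and Me3SiCl at −78 °C give the kinetic silyl enol ether F5. N-Bromosuccinimide converts F5 into the bromomethyl ketone acetal F6. Aqueous CF3CO2H gives the bromo keto aldehyde F7. SmI2 in THF at −78 °C then effects an intramolecular Reformatsky-type aldol addition, and the route is rejoined at 8.

**Further compounds**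

F1 | step 24 | (E)-penta-2,4-dienoyl isomer of 36 | CC(=O)O/C=C/C1=C[C@H](Oc3ccc(cc3)C[C@@]4(O)NC(=O)/C(=C(\O)/C=C/C=C)[C@@H]4O)[C@@H]2[C@@H](C)C[C@@H](C)C[C@@H]12
F2 | step 24 | epimer of 37 at the acyl-bearing ring A carbon | C=C[C@@H]1[C@@H](OC(C)=O)C=C2[C@@H]3C[C@H](C)C[C@H](C)[C@H]3[C@H]3Oc4ccc(cc4)C[C@@]4(O)NC(=O)/C(=C(\O)[C@@H]1[C@@H]23)[C@@H]4O
F3 | step 25 | tris(trimethylsilyl) ether of 37 (enol, C-4 and C-5 oxygens of the lactam) | C=C[C@@H]1[C@@H](OC(C)=O)C=C2[C@@H]3C[C@H](C)C[C@H](C)[C@H]3[C@H]3Oc4ccc(cc4)C[C@@]4(O[Si](C)(C)C)NC(=O)/C(=C(\O[Si](C)(C)C)[C@H]1[C@@H]23)[C@@H]4O[Si](C)(C)C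
F4 | step 25 | tris(trimethylsilyl) ether of 38 | C=C[C@@H]1[C@@H](N(N=C(C)C)S(=O)(=O)c5ccccc5[N+](=O)[O-])C=C2[C@@H]3C[C@H](C)C[C@H](C)[C@H]3[C@H]3Oc4ccc(cc4)C[C@@]4(O[Si](C)(C)C)NC(=O)/C(=C(\O[Si](C)(C)C)[C@H]1[C@@H]23)[C@@H]4O[Si](C)(C)C
F5 | step 6 | trimethylsilyl enol ether of 6 (terminal) | C=C(O[Si](C)(C)C)[C@@H]1C[C@H](C)C[C@H](C)[C@H]1C(OC)OC
F6 | step 6 | bromomethyl ketone acetal | BrCC(=O)[C@@H]1C[C@H](C)C[C@H](C)[C@H]1C(OC)OC
F7 | step 6 | 2-(bromoacetyl)-4,6-dimethylcyclohexane-1-carbaldehyde, all-equatorial | BrCC(=O)[C@@H]1C[C@H](C)C[C@H](C)[C@H]1C=O
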